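**Retrosynthetic overview**

1. Target 22 is an oxane (O1, C2 bearing ring B, C3, C4 bearing the axial acetate, C5, C6 bearing the ring A ethyl chain; C2 and C6 cis). It is traced back through O-debenzylation, acetylation and two hydride deliveries (C6, then C4) to the (2S)-2-aryl-2,3-dihydro-4H-pyran-4-one 17.
2. 17 comes from a catalyst-controlled conjugate arylation (C2–ring B bond) of the flat, achiral 4-pyranone 9 with boronic acid 16.
3. 9 comes from a hetero-Diels–Alder reaction of acylketene 7 (O1=C6–C5=C4=O, released from dioxinone 5 by loss of acetone) with butyl vinyl ether 6 (C2=C3). This forms O1–C2 and C3–C4 at once; butanol is then lost.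
4. Enabling feature: O1 and the C4 oxygen are 1,3-related through C5 (a latent β-ketoacyl unit), and C2 is an O1-bound CH carrying only ring B. C2 can therefore enter as the alkoxy-bearing carbon of an enol ether, and ring B can be added afterwards to the pyranone.
5. Ring order: 1,3-dioxinone (temporary ring) → 4-pyranone (step 3) → dihydropyranone → oxane; rings A and B come from purchased arenes.

Key step: step 3

Remark on the chemistry: ring atoms are numbered throughout as in the target oxane; the ligand enantiomer in step 7 is assigned by analogy with arylations of chromones and 3-substituted cyclohexenones and is exchanged for its antipode if the (2R) product should prevail.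

**Route**

Step 1
Reactants: 1 [4-(benzyloxy)-3-methoxyphenyl]methanol
Product: 2 1-(benzyloxy)-4-(bromomethyl)-2-methoxybenzene
Conditions: PBr3 (0.4 equiv), CH2Cl2, 0 °C
Reagents that add atoms: phosphorus tribromide, BrP(Br)Br
Why: Substitution of an electron-rich benzylic alcohol by bromide via its bromophosphite ester is routine at 0 °C, leaves the aryl benzyl ether untouched and involves no stereocenter.

Step 2
Reactants: 3 2,2,6-trimethyl-4H-1,3-dioxin-4-one; 2 1-(benzyloxy)-4-(bromomethyl)-2-methoxybenzene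
Product: 5 6-{2-[4-(benzyloxy)-3-methoxyphenyl]ethyl}-2,2-dimethyl-4H-1,3-dioxin-4-one, via lithium dienolate 4 (not isolated)
Conditions: LiN(i-Pr)2 (1.1 equiv), THF, −78 °C; then 2, DMPU, −78 to −40 °C
Reagents that add atoms: none
Why: γ-Alkylation of a vinylogous ester dienolate, in which the amide base removes a proton of the 6-methyl group and the extended enolate 4 should attack the reactive benzylic bromide through its terminal carbon in the presence of DMPU, no stereocenter being formed.

Step 3
Reactants: 5 6-{2-[4-(benzyloxy)-3-methoxyphenyl]ethyl}-2,2-dimethyl-4H-1,3-dioxin-4-one; 6 butyl vinyl ether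
Product: 9 2-{2-[4-(benzyloxy)-3-methoxyphenyl]ethyl}-4H-pyran-4-one, via acylketene 7 (not isolated), via butoxydihydropyranone 8 (not isolated)
Conditions: 6 (5 equiv), toluene, 110 °C, sealed tube; then TsOH·H2O (0.1 equiv), THF/H2O, rt
Reagents that add atoms: none
Why: Heating opens dioxinone 5 by a retro-hetero-Diels–Alder reaction with loss of acetone to acylketene 7, an s-cis 1-oxadiene O1=C6–C5=C4 whose ketene carbon C4 is strongly electrophilic. The electron-rich enol ether 6 then adds in a concerted, asynchronous hetero-[4+2] cycloaddition in which its CH2 carbon (C3) bonds to C4 and the acyl oxygen O1 bonds to the butoxy-bearing carbon C2, so the six-membered ring is closed by an intermolecular cycloaddition that makes both ring bonds in one transition state. The closest known reaction type is the thermolysis of 6-substituted 2,2-dimethyl-1,3-dioxin-4-ones or acyl Meldrum's acids in the presence of vinyl ethers to give 2-alkoxy-2,3-dihydro-4H-pyran-4-ones, followed by acid-induced loss of the alcohol to the 4-pyranone. The only stereocenter formed, the acetal carbon C2 of 8, is racemic and is erased when TsOH expels butanol, so no stereocontrol is asked of this step. The selectivities needed are regiochemistry, secured by the matched polarization of the partners (nucleophilic β-carbon of the enol ether, electrophilic ketene carbon), and chemoselectivity against acylketene dimerization, secured by the excess of 6 and the slow thermal release of 7.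

Step 4
Reactants: 10 5-bromo-2-hydroxy-3-methoxybenzaldehyde
Product: 12 5-bromo-3-methoxybenzene-1,2-diol, via aryl formate 11 (not isolated)
Conditions: 30% aq. H2O2, NaOH, H2O, 0 °C to rt, under N2; then HCl
Reagents that add atoms: hydrogen peroxide, OO
Why: Dakin oxidation, in which hydroperoxide adds to the aldehyde ortho to the phenoxide, aryl migration gives formate 11 and its hydrolysis in the basic medium should deliver the catechol without touching the aryl bromide.

Step 5
Reactants: 12 5-bromo-3-methoxybenzene-1,2-diol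
Product: 13 1,2-bis(benzyloxy)-5-bromo-3-methoxybenzene
Conditions: BnBr (2.3 equiv), K2CO3 (3 equiv), DMF, 60 °C
Reagents that add atoms: benzyl bromide, BrCc1ccccc1
Why: Williamson etherification of both phenols under carbonate base is standard and installs the same benzyl protection as on ring A, so that one final hydrogenolysis frees all three phenols.

Step 6
Reactants: 13 1,2-bis(benzyloxy)-5-bromo-3-methoxybenzene
Product: 16 [3,4-bis(benzyloxy)-5-methoxyphenyl]boronic acid, via aryllithium 14 (not isolated), via lithium triisopropoxyborate 15 (not isolated)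
Conditions: n-BuLi (1.1 equiv), THF, −78 °C; B(Oi-Pr)3 (1.5 equiv), −78 °C to rt; then 1 M HCl
Reagents that add atoms: triisopropyl borate, CC(C)OB(OC(C)C)OC(C)C; water, O
Why: Bromine–lithium exchange at −78 °C gives aryllithium 14, which is trapped by the borate ester as 15 and hydrolysed to the boronic acid, a standard lithiation–borylation that tolerates aryl benzyl ethers at low temperature.

Step 7
Reactants: 9 2-{2-[4-(benzyloxy)-3-methoxyphenyl]ethyl}-4H-pyran-4-one; 16 [3,4-bis(benzyloxy)-5-methoxyphenyl]boronic acid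
Product: 17 (2S)-2-[3,4-bis(benzyloxy)-5-methoxyphenyl]-6-{2-[4-(benzyloxy)-3-methoxyphenyl]ethyl}-2,3-dihydro-4H-pyran-4-one
Conditions: 16 (1.5 equiv), Pd(OCOCF3)2 (5 mol %), (R)-4-tert-butyl-2-(pyridin-2-yl)-4,5-dihydrooxazole (6 mol %), NH4PF6 (30 mol %), H2O (5 equiv), ClCH2CH2Cl, 60 °C
Reagents that add atoms: none
Why: Asymmetric conjugate addition of an arylboronic acid to a β-oxygenated cyclic enone under a cationic divalent palladium pyridine-oxazoline catalyst, a reaction type established for chromones (benzo-fused 4-pyranones), in which the arylpalladium species inserts the unsubstituted C2=C3 enone of 9 at the O-bound CH while the more hindered alkyl-substituted enone is left alone, the chiral ligand selects the enone face and so sets C2, and protonolysis of the palladium enolate by water releases 17.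

Step 8
Reactants: 17 (2S)-2-[3,4-bis(benzyloxy)-5-methoxyphenyl]-6-{2-[4-(benzyloxy)-3-methoxyphenyl]ethyl}-2,3-dihydro-4H-pyran-4-one
Product: 19 (2S,6S)-2-[3,4-bis(benzyloxy)-5-methoxyphenyl]-6-{2-[4-(benzyloxy)-3-methoxyphenyl]ethyl}oxan-4-one, via lithium enolate 18 (not isolated)
Conditions: LiBH(s-Bu)3 (1.05 equiv), THF, −78 °C; then AcOH, −78 °C
Reagents that add atoms: none
Why: Conjugate (1,4-) reduction of a 2,3-dihydro-4H-pyran-4-one by a bulky borohydride, in which hydride should add axially at C6 and anti to the pseudo-equatorial C2 aryl group through a chair-like enolate 18, so that the side chain ends equatorial and cis to the aryl group (substrate control from C2), and cold protonation gives the ketone.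

Step 9
Reactants: 19 (2S,6S)-2-[3,4-bis(benzyloxy)-5-methoxyphenyl]-6-{2-[4-(benzyloxy)-3-methoxyphenyl]ethyl}oxan-4-one
Product: 20 (2S,4S,6S)-2-[3,4-bis(benzyloxy)-5-methoxyphenyl]-6-{2-[4-(benzyloxy)-3-methoxyphenyl]ethyl}oxan-4-ol
Conditions: LiBH(s-Bu)3 (1.5 equiv), THF, −78 °C; then AcOH, H2O
Reagents that add atoms: none
Why: Diastereoselective 1,2-reduction in which the bulky hydride should attack the 2,6-diequatorial oxan-4-one from the equatorial direction and give the axial alcohol, trans to both ring substituents, which sets C4 by substrate control.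

Step 10
Reactants: 20 (2S,4S,6S)-2-[3,4-bis(benzyloxy)-5-methoxyphenyl]-6-{2-[4-(benzyloxy)-3-methoxyphenyl]ethyl}oxan-4-ol
Product: 21 (2S,4S,6S)-2-[3,4-bis(benzyloxy)-5-methoxyphenyl]-6-{2-[4-(benzyloxy)-3-methoxyphenyl]ethyl}oxan-4-yl acetate
Conditions: Ac2O, pyridine, DMAP (cat.), CH2Cl2, rt
Reagents that add atoms: acetic anhydride, CC(=O)OC(C)=O
Why: Acylation of the only free hydroxyl group under nucleophilic catalysis by DMAP proceeds with retention at C4, the phenols being still masked as benzyl ethers.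

Step 11
Reactants: 21 (2S,4S,6S)-2-[3,4-bis(benzyloxy)-5-methoxyphenyl]-6-{2-[4-(benzyloxy)-3-methoxyphenyl]ethyl}oxan-4-yl acetate
Product: 22 (2S,4S,6S)-2-(3,4-dihydroxy-5-methoxyphenyl)-6-[2-(4-hydroxy-3-methoxyphenyl)ethyl]oxan-4-yl acetate
Conditions: H2 (1 atm), Pd/C (10%), EtOAc, rt
Reagents that add atoms: none
Why: Hydrogenolysis of the three aryl benzyl ethers over Pd/C under neutral conditions at ambient pressure is expected to be faster than cleavage of the cyclic benzylic C2–O1 bond and leaves the acetate and all three stereocenters untouched.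

**Compound list**

1 | [4-(benzyloxy)-3-methoxyphenyl]methanol | COc1cc(CO)ccc1OCc1ccccc1 | starting material
2 | 1-(benzyloxy)-4-(bromomethyl)-2-methoxybenzene | COc1cc(CBr)ccc1OCc1ccccc1 | intermediate
3 | 2,2,6-trimethyl-4H-1,3-dioxin-4-one | CC1=CC(=O)OC(C)(C)O1 | starting material
4 | lithium 2,2-dimethyl-6-methylidene-6H-1,3-dioxin-4-olate (lithium dienolate of 3) | [Li+].[O-]C1=CC(=C)OC(C)(C)O1 | intermediate
5 | 6-{2-[4-(benzyloxy)-3-methoxyphenyl]ethyl}-2,2-dimethyl-4H-1,3-dioxin-4-one | COc1cc(CCC2=CC(=O)OC(C)(C)O2)ccc1OCc1ccccc1 | intermediate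
6 | butyl vinyl ether | C=COCCCC | starting material
7 | 5-[4-(benzyloxy)-3-methoxyphenyl]-3-oxopent-1-en-1-one (acylketene) | COc1cc(CCC(=O)C=C=O)ccc1OCc1ccccc1 | intermediate
8 | racemic 6-{2-[4-(benzyloxy)-3-methoxyphenyl]ethyl}-2-butoxy-2,3-dihydro-4H-pyran-4-one | COc1cc(CCC2=CC(=O)CC(OCCCC)O2)ccc1OCc1ccccc1 | intermediate
9 | 2-{2-[4-(benzyloxy)-3-methoxyphenyl]ethyl}-4H-pyran-4-one | COc1cc(CCC2=CC(=O)C=CO2)ccc1OCc1ccccc1 | intermediate
10 | 5-bromo-2-hydroxy-3-methoxybenzaldehyde | COc1cc(Br)cc(C=O)c1O | starting material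
11 | 5-bromo-2-hydroxy-3-methoxyphenyl formate | COc1cc(Br)cc(OC=O)c1O | intermediate
12 | 5-bromo-3-methoxybenzene-1,2-diol | COc1cc(Br)cc(O)c1O | intermediate
13 | 1,2-bis(benzyloxy)-5-bromo-3-methoxybenzene | COc1cc(Br)cc(OCc2ccccc2)c1OCc1ccccc1 | intermediate
14 | [3,4-bis(benzyloxy)-5-methoxyphenyl]lithium | [Li]c1cc(OC)c(OCc2ccccc2)c(OCc2ccccc2)c1 | intermediate
15 | lithium [3,4-bis(benzyloxy)-5-methoxyphenyl]tri(propan-2-yloxy)borate | [Li+].COc1cc([B-](OC(C)C)(OC(C)C)OC(C)C)cc(OCc2ccccc2)c1OCc1ccccc1 | intermediate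
16 | [3,4-bis(benzyloxy)-5-methoxyphenyl]boronic acid | COc1cc(B(O)O)cc(OCc2ccccc2)c1OCc1ccccc1 | intermediate
17 | (2S)-2-[3,4-bis(benzyloxy)-5-methoxyphenyl]-6-{2-[4-(benzyloxy)-3-methoxyphenyl]ethyl}-2,3-dihydro-4H-pyran-4-one | COc1cc(CCC2=CC(=O)C[C@@H](c3cc(OCc4ccccc4)c(OCc4ccccc4)c(OC)c3)O2)ccc1OCc1ccccc1 | intermediate
18 | lithium (2S,6S)-2-[3,4-bis(benzyloxy)-5-methoxyphenyl]-6-{2-[4-(benzyloxy)-3-methoxyphenyl]ethyl}-3,6-dihydro-2H-pyran-4-olate | [Li+].COc1cc(CC[C@H]2C=C([O-])C[C@@H](c3cc(OCc4ccccc4)c(OCc4ccccc4)c(OC)c3)O2)ccc1OCc1ccccc1 | intermediate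
19 | (2S,6S)-2-[3,4-bis(benzyloxy)-5-methoxyphenyl]-6-{2-[4-(benzyloxy)-3-methoxyphenyl]ethyl}oxan-4-one | COc1cc(CC[C@H]2CC(=O)C[C@@H](c3cc(OCc4ccccc4)c(OCc4ccccc4)c(OC)c3)O2)ccc1OCc1ccccc1 | intermediate
20 | (2S,4S,6S)-2-[3,4-bis(benzyloxy)-5-methoxyphenyl]-6-{2-[4-(benzyloxy)-3-methoxyphenyl]ethyl}oxan-4-ol | COc1cc(CC[C@H]2C[C@H](O)C[C@@H](c3cc(OCc4ccccc4)c(OCc4ccccc4)c(OC)c3)O2)ccc1OCc1ccccc1 | intermediate
21 | (2S,4S,6S)-2-[3,4-bis(benzyloxy)-5-methoxyphenyl]-6-{2-[4-(benzyloxy)-3-methoxyphenyl]ethyl}oxan-4-yl acetate | COc1cc(CC[C@H]2C[C@H](OC(C)=O)C[C@@H](c3cc(OCc4ccccc4)c(OCc4ccccc4)c(OC)c3)O2)ccc1OCc1ccccc1 | intermediate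
22 | (2S,4S,6S)-2-(3,4-dihydroxy-5-methoxyphenyl)-6-[2-(4-hydroxy-3-methoxyphenyl)ethyl]oxan-4-yl acetate | COc1cc(CC[C@H]2C[C@H](OC(C)=O)C[C@@H](c3cc(O)c(O)c(OC)c3)O2)ccc1O | target

**Step count and risks**

Total step count: 11. Longest linear sequence: 8 steps (steps 1, 2, 3, 7, 8, 9, 10, 11; the branch through steps 4, 5, 6 is equally long).

Steps most likely to fail:

Step 7. The arylpalladium species may insert the weakly electrophilic monocyclic pyranone too slowly, the electron-rich boronic acid may protodeboronate, or 17 may lose optical purity through reversible retro-oxa-Michael ring opening. The fallback sets out from dioxinone 5 and aryl bromide 13 and returns at ketone 19. Heating 5 with methanol in toluene traps the acylketene as methyl 5-[4-(benzyloxy)-3-methoxyphenyl]-3-oxopentanoate F1. Noyori asymmetric hydrogenation (H2, RuCl2[(S)-BINAP], MeOH) should give methyl (3S)-5-[4-(benzyloxy)-3-methoxyphenyl]-3-hydroxypentanoate F2, which MeNH(OMe)·HCl and i-PrMgCl convert into (3S)-5-[4-(benzyloxy)-3-methoxyphenyl]-3-hydroxy-N-methoxy-N-methylpentanamide F3. Separately, bromine–lithium exchange on 13 (n-BuLi) and acylation with N-methoxy-N-methylacetamide gives 1-[3,4-bis(benzyloxy)-5-methoxyphenyl]ethan-1-one F4. The lithium enolate of F4 (excess LiN(i-Pr)2, THF, −78 °C) is acylated by F3 in a Claisen condensation to (5S)-1-[3,4-bis(benzyloxy)-5-methoxyphenyl]-7-[4-(benzyloxy)-3-methoxyphenyl]-5-hydroxyheptane-1,3-dione F5. TsOH in toluene cyclodehydrates this to (2S)-6-[3,4-bis(benzyloxy)-5-methoxyphenyl]-2-{2-[4-(benzyloxy)-3-methoxyphenyl]ethyl}-2,3-dihydro-4H-pyran-4-one F6. Hydrogenation of its enone double bond (H2, Pd/C, 2,2'-bipyridyl, EtOAc) from the face opposite the side chain should then give 19 without loss of the benzyl ethers.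

Step 2. The dienolate may be alkylated at its α-carbon instead of the terminal carbon, be alkylated twice, or condense with unreacted dioxinone. The fallback sets out from bromide 2 and returns at dioxinone 5. The dianion of tert-butyl acetoacetate (NaH, then n-BuLi, THF, 0 °C) is alkylated at its terminal carbon by 2 to give tert-butyl 5-[4-(benzyloxy)-3-methoxyphenyl]-3-oxopentanoate F7. Acetone with trifluoroacetic anhydride and trifluoroacetic acid then closes the dioxinone ring to 5.

Step 8. Hydride may add 1,2 to the carbonyl group instead of 1,4, or the ketone may be reduced further once it is set free. The fallback sets out from 17 and returns at 19. It replaces hydride delivery by heterogeneous hydrogenation of the C5=C6 double bond (H2, Pd/C, 2,2'-bipyridyl, EtOAc), which should add hydrogen to the face opposite the C2 aryl group while the amine additive suppresses cleavage of the aryl benzyl ethers; it makes no new compound.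

**Further compounds**

F1 | step 7 | methyl 5-[4-(benzyloxy)-3-methoxyphenyl]-3-oxopentanoate | COC(=O)CC(=O)CCc1ccc(OCc2ccccc2)c(OC)c1
F2 | step 7 | methyl (3S)-5-[4-(benzyloxy)-3-methoxyphenyl]-3-hydroxypentanoate | COC(=O)C[C@@H](O)CCc1ccc(OCc2ccccc2)c(OC)c1
F3 | step 7 | (3S)-5-[4-(benzyloxy)-3-methoxyphenyl]-3-hydroxy-N-methoxy-N-methylpentanamide | CON(C)C(=O)C[C@@H](O)CCc1ccc(OCc2ccccc2)c(OC)c1
F4 | step 7 | 1-[3,4-bis(benzyloxy)-5-methoxyphenyl]ethan-1-one | CC(=O)c1cc(OC)c(OCc2ccccc2)c(OCc2ccccc2)c1
F5 | step 7 | (5S)-1-[3,4-bis(benzyloxy)-5-methoxyphenyl]-7-[4-(benzyloxy)-3-methoxyphenyl]-5-hydroxyheptane-1,3-dione | COc1cc(CC[C@H](O)CC(=O)CC(=O)c2cc(OC)c(OCc3ccccc3)c(OCc3ccccc3)c2)ccc1OCc1ccccc1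
F6 | step 7 | (2S)-6-[3,4-bis(benzyloxy)-5-methoxyphenyl]-2-{2-[4-(benzyloxy)-3-methoxyphenyl]ethyl}-2,3-dihydro-4H-pyran-4-one | COc1cc(CC[C@H]2CC(=O)C=C(c3cc(OC)c(OCc4ccccc4)c(OCc4ccccc4)c3)O2)ccc1OCc1ccccc1
F7 | step 2 | tert-butyl 5-[4-(benzyloxy)-3-methoxyphenyl]-3-oxopentanoate | CC(C)(C)OC(=O)CC(=O)CCc1ccc(OCc2ccccc2)c(OC)c1
F0 | step 8 | none | none
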